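I count J first. J is the limiting reagent, and if one X goes per L, turning over the whole of J spends a quarter of X. So X holds steady, the pseudo-first-order case.

| setting | summer | dusk | autumn | dawn | Sunday's | Tuesday's | Monday's |
|---|---|---|---|---|---|---|---|
| J | 0.10 M | 0.10 M | 0.10 M | 0.050 M | 0.10 M (fed, over 8.0 min) | 0.10 M | 0.10 M |
| X | 4 equiv | 2.7 equiv | 6 equiv | 4 equiv | 4.00 equiv | 4.00 equiv | 4.00 equiv (fed, over 8.0 min) |
| remark | run made earlier | run made earlier | run made earlier | run made earlier | all else is in the flask from the start; the feed brings no volume worth counting | everything together at the start | all else is in the flask from the start; the feed brings no volume worth counting |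
| time |  |  |  |  | 20 min | 20 min | 20 min |

| run | time / min | L / % | G / % |
|---|---|---|---|
| summer | 0.667 | 0 | 0.4 |
| summer | 2.00 | 1.7 | 0 |
| summer | 3.00 | 2.1 | 0.3 |
| summer | 5.00 | 4.2 | 0.6 |
| summer | 8.00 | 6.8 | 2.8 |
| summer | 10.0 | 9.0 | 4.2 |
| summer | 12.0 | 11.2 | 5.1 |
| dusk | 1.00 | 0.8 | 0.2 |
| dusk | 1.33 | 0.1 | 0.7 |
| dusk | 2.00 | 0.8 | 0 |
| dusk | 3.00 | 1.6 | 1.0 |
| dusk | 5.00 | 3.3 | 0.9 |
| dusk | 8.00 | 4.9 | 1.8 |
| dusk | 12.0 | 8.4 | 4.6 |
| autumn | 0.667 | 0.3 | 0 |
| autumn | 2.00 | 2.7 | 0 |
| autumn | 3.00 | 3.3 | 0.4 |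
| autumn | 5.00 | 5.7 | 1.6 |
| autumn | 8.00 | 9.1 | 2.6 |
| autumn | 10.0 | 12.4 | 3.1 |
| autumn | 12.0 | 15.0 | 6.2 |
| dawn | 2.50 | 1.0 | 0.1 |
| dawn | 5.00 | 1.6 | 1.8 |
| dawn | 8.00 | 3.2 | 3.3 |
| dawn | 10.0 | 4.2 | 3.6 |
| dawn | 12.0 | 6.6 | 5.2 |

(readings scatter by 0.5 percentage points)



1. the flask that comes out highest in share of L in L plus G, or "all alike" when all lie within 1.5 percentage points (Sunday's / Tuesday's / Monday's / all alike)
2. share of L in L plus G at the end, Sunday's
3. share of L in L plus G at the end, Tuesday's
4. share of L in L plus G at the end, Monday's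

**My measure.** I call X-time the concentration of X summed over the minutes. Summer's 11.2% of L after 12.0 min gives 0.0233 M⁻¹ min⁻¹, the yield of L per X-time.

**First doubt.** Autumn gives 0.0208 M⁻¹ min⁻¹ and dusk 0.0259 M⁻¹ min⁻¹, so autumn's is lower by 19.7%, while a reading of 8.4% carries 0.5 percentage points. I cannot compute that gap away, so I keep summer's value, which has the asked charge of X.

**Three flasks.** Tuesday's X-time gives L of 18.7%. In Monday's, the steady feed of X costs 4.00 min of X-time. In Sunday's, J arrives late by that same average, so each gives L of 14.9%.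

**Second doubt.** G may not follow X-time: at 12.0 min it reads 4.6% in dusk, 5.1% in summer and 6.2% in autumn, a rise with X of 1.6 points in all, where each reading carries 0.5 points. But dawn, with half of summer's X, reads 5.2% at 12.0 min, no lower than summer, so I take that rise as scatter and treat G as free of X-time. Extending summer's late slope gives G of 9.70% for Tuesday's and Monday's. The same delay lowers Sunday's to 7.40%. My shares are 66.8% for Sunday's, 65.8% for Tuesday's and 60.6% for Monday's. Sunday's leads Tuesday's by less than the margin, but Monday's lies far enough below that the flasks are not alike.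

**The forecast.** It names Sunday's, with 65%, 63% and 57% in that same flask order, reading G as “a first-order route through a hidden intermediate”. Its order is mine, though its Tuesday's and Monday's stand lower.

**The result.** Sunday's gives 64.3%, Tuesday's 61.1% and Monday's 57.4%, so Sunday's leads.

    J ⇌ Q (K = 2.60, k = 0.0120 s⁻¹)
    D → G (k = 0.00150 s⁻¹)
    J ⇌ Z (K = 0.820, k = 0.00260 s⁻¹)
    Q → D (k = 3.60 × 10⁻⁴ s⁻¹)
    X + Z → L (k = 0.00340 M⁻¹ s⁻¹)

**The neighbour flask.** Tuesday's holds 38.2% of Q, yet its L is 17.7% against my 18.7%, and Monday's is 15.4% against 14.9%. The neighbour is Sunday's with 10.0 equiv of X. X-time promises L of 37.3%, and with Sunday's G of 8.09% a share of 82.2%. That flask gives less L: L is 25.9%, G is 7.87%, and the share is 76.7%.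

The data are simulated from invented constants, noise included.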